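In the blue flask I charge 0.050 M of first end groups against 0.0950 M of second end groups, so first end groups are the limiting reagent. Their balance is simple: what I charged equals what is left plus links plus side product A plus side product B, with one side product B counted as two. A point lost from links therefore stands in a side product or goes back to first end groups.

| setting | dusk | spring | blue | green | teal | amber | red |
|---|---|---|---|---|---|---|---|
| first end groups | 0.074 M | 1.3 M | 0.050 M | 0.10 M | 0.20 M | 0.40 M | 0.80 M |
| second end groups | 0.095 M | 0.095 M | 0.0950 M | 0.0950 M | 0.0950 M | 0.0950 M | 0.0950 M |
| remark | run made earlier | run made earlier |  |  |  |  |  |
| time |  |  | 5.0 min | 5.0 min | 5.0 min | 5.0 min | 5.0 min |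

| run | time / min | links / % |
|---|---|---|
| dusk | 1.33 | 72.9 |
| dusk | 2.50 | 65.0 |
| dusk | 4.00 | 55.4 |
| dusk | 5.00 | 51.1 |
| spring | 0.417 | 1.0 |
| spring | 1.00 | 1.7 |
| spring | 2.00 | 1.6 |
| spring | 5.00 | 1.1 |

(readings scatter by 1 percentage point)

- in percentages every species weighs as the first end groups in it: one side product B counts as two
- what may be going on: first end groups + second end groups <-> links + released group; links + released group -> side product A; first end groups + links -> side product B
- "hardly changes" means that all values lie within two and a half points (for a concentration: within two and a half percent of the largest)

* [links] at the end for blue, green, teal, amber, red, in this order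
* the course of these numbers from the first flask to the last (falls, then rises / rises all the way / falls all the way / hardly changes / rises, then falls)

The dusk flask is also short of first end groups, so I read the rates there. Up to the first reading, links gain on average 0.548 min⁻¹, taken as a fraction of the charge, and the second reading already stands lower. Between the first and last readings they fall on average at 0.0968 min⁻¹, as read from the dusk run. This fade rate, the share of the links lost per minute once the links are falling, is what I carry.

The fade accumulates as a factor: in dusk, from 1.33 min to 5.0 min, it leaves 0.701 of the links. If I take dusk's first share for blue and apply this factor, I reckon 0.0256 M of links at the end. Dusk's last reading stands for 0.0378 M of links, more than my blue figure. Spring's last reading stands for 0.0143 M, with a scatter of 1 percentage point of a far larger charge, and that is less than dusk's figure. So I expect the row to rise and then fall.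

The forecast gives 0.027 M, 0.04 M, 0.024 M, 0.016 M and 0.014 M, a course that rises, then falls, on the ground that “excess first end groups consume them”.

The flasks give 0.0311 M, 0.0390 M, 0.0206 M, 0.00340 M and 6.83 × 10⁻⁵ M, a course that rises, then falls.

    first end groups + second end groups ⇌ links + released group (K = 17.0, k = 0.651 M⁻¹ s⁻¹)
    links + released group → side product A (k = 0.0371 M⁻¹ s⁻¹)
    first end groups + links → side product B (k = 0.0337 M⁻¹ s⁻¹)

In blue, the step making links has done half of its turnover up to the asked time by 0.203 min. The step from links and released group to side product A has 17% of its turnover up to the asked time behind it at 1.00 min, and side product A stands at 29.3% of the charge at 5.00 min. My blue figure of 0.0256 M lies below the 0.0311 M found. Carrying 0.0968 min⁻¹ through green from 53.0% of links at 2.50 min gives 41.6% at 5.00 min, more than the 39.0% of links that green holds.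

All runs were generated by integration with made-up constants.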